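Locants are those of the nonanolide ring: C1 is the lactone carbonyl, C8 the ring carbon on the ring oxygen O1.

**Plan**

Retrosynthesis: (a) the ester bond between O–C7 and the side chain; (b) the ring bond C7–C8, which opens the nine-membered lactone to a vinyl ester of the C1 acid that carries a C7 aldehyde; (c) C2–C3 (anti-crotylation) and C5–C6 (syn-aldol) on either side of a methacrolein unit (C3–C4–C5).
Enabling feature: in the ring, C8 is a CH(CH3) bonded to the lactone oxygen O1 and sits next to the secondary carbinol carbon C7 (vicinal C7/C8 dioxygenation). O–CH(CH3)–[M] is what Markovnikov hydrogen-atom transfer to a vinyl ester gives and C7–OH is the trace of an aldehyde, so one reductive alkene–aldehyde coupling closes the ring, creates the C8 methyl group and both C7 and C8, and leaves C7–OH as the only free hydroxyl.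
Forward order: Evans aldol (C5, C6) → epoxidation and lactonisation to a γ-lactone C7(=O)–O–C4, a temporary ring that fixes C4 and tells the chain ends apart → crotylation (C2, C3) → reductive opening of the γ-lactone and persilylation → C1 acid → vinyl ester → C7 aldehyde → ring closure C7–C8 → acylation of C7–OH → desilylation → semi-hydrogenation.
Stereochemistry: C5/C6 from the oxazolidinone auxiliary; C4 from hydroxyl-directed epoxidation followed by SN2 lactonisation (inversion); C2/C3 from the chiral crotylborane; C7 (Felkin–Anh) and C8 (cyclic transition state) in the ring closure; the side-chain carbinol from Alpine-Borane reduction; the (Z)-alkene from syn addition of H2.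

Key step: step 12

**Route**

Step 1
Reactants: 1 (S)-4-benzyl-3-propanoyl-1,3-oxazolidin-2-one; 2 methacrolein
Product: 4 (S)-4-benzyl-3-[(2S,3S)-3-hydroxy-2,4-dimethylpent-4-enoyl]-1,3-oxazolidin-2-one, via boron enolate 3 (not isolated)
Conditions: Bu2BOTf, i-Pr2NEt, CH2Cl2, −78 → 0 °C; 2, −78 → 0 °C; H2O2, MeOH, pH 7 buffer
Reagents that add atoms: none
Why: Evans syn aldol, in which the Z-boron enolate 3 reacts through a closed Zimmerman–Traxler transition state with one enolate face shielded by the benzyl group of the (S)-auxiliary, which should set C6 and C5 with the 2,3-syn relationship and the required absolute configuration.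

Step 2
Reactants: 4 syn-aldol imide
Product: 6 (3S,4S,5S)-4-hydroxy-5-(hydroxymethyl)-3,5-dimethyloxolan-2-one, via epoxy alcohol 5 (not isolated)
Conditions: VO(acac)2 (5 mol %), t-BuOOH, CH2Cl2, 0 °C → rt; then CSA (10 mol %), H2O (2 equiv), rt
Reagents that add atoms: tert-butyl hydroperoxide, CC(C)(C)OO; water, O
Why: Hydroxyl-directed vanadium epoxidation of the 2-substituted allylic alcohol should give the erythro (anti) epoxy alcohol 5 under A(1,2) control, and the imide carbonyl then opens the tertiary epoxide carbon C4 in a 5-exo SN2 manner with inversion (neighbouring-group lactonisation, as in halolactonisation of acyl oxazolidinones), so that hydrolysis of the iminium ether expels the auxiliary and leaves the γ-lactone with C4–O syn to C5–OH.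

Step 3
Reactants: 6 dihydroxy γ-lactone
Product: 7 (3S,4S,5S)-3,5-dimethyl-4-(triethylsilyloxy)-5-[(triethylsilyloxy)methyl]oxolan-2-one
Conditions: TESOTf (2.5 equiv), 2,6-lutidine, CH2Cl2, −78 → 0 °C
Reagents that add atoms: triethylsilyl triflate, CC[Si](CC)(CC)OS(=O)(=O)C(F)(F)F
Why: Silyl triflate silylation protects the primary and the hindered secondary hydroxyl group without touching a stereocentre.

Step 4
Reactants: 7 bis-silyl ether
Product: 8 (2R,3S,4S)-2,4-dimethyl-5-oxo-3-(triethylsilyloxy)oxolane-2-carbaldehyde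
Conditions: (COCl)2, DMSO, CH2Cl2, −78 → −30 °C; Et3N, −78 → 0 °C
Reagents that add atoms: none
Why: Under Swern conditions a primary triethylsilyl ether is cleaved and oxidised in one operation while the secondary one survives (selective oxidative desilylation), and the aldehyde formed cannot epimerise because its α-carbon C4 is quaternary.

Step 5
Reactants: 8 lactone aldehyde
Product: 9 (3S,4S,5S)-5-[(1R,2R)-1-hydroxy-2-methylbut-3-en-1-yl]-3,5-dimethyl-4-(triethylsilyloxy)oxolan-2-one
Conditions: (E)-crotyl-B(Ipc)2 [generated in situ from (+)-Ipc2BOMe, trans-but-2-ene, n-BuLi, KOt-Bu, BF3·OEt2], THF, −78 °C; H2O2, pH 7 buffer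
Reagents that add atoms: (E)-crotyldiisopinocampheylborane of the (−)-α-pinene series, C/C=C/CB([C@H]1C[C@H]2C[C@@H]([C@@H]1C)C2(C)C)[C@H]1C[C@H]2C[C@@H]([C@@H]1C)C2(C)C
Why: Brown crotylboration, in which the (E)-crotylborane reacts through a chair Zimmerman–Traxler transition state to give the 2,3-anti relationship and the isopinocampheyl groups direct attack to the Re face of the aldehyde (C3–OH syn to the C4 oxygen); (E)-crotylboron reagents have only a weak intrinsic Felkin/Cornforth bias toward α-oxygenated aldehydes, so reagent control should prevail in this mismatched case.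

Step 6
Reactants: 9 homoallylic alcohol lactone
Product: 10 (2R,3S,4S,5R,6R)-2,4,6-trimethyl-3-(triethylsilyloxy)oct-7-ene-1,4,5-triol
Conditions: LiBH4, THF, MeOH (1 equiv), 0 °C → rt
Reagents that add atoms: none
Why: Hydride reduction of the γ-lactone (the temporary ring) gives the primary C7 and tertiary C4 alcohols without touching the alkene, and any earlier translactonisation or silyl migration is harmless because the same carbon skeleton results and every hydroxyl is silylated next.

Step 7
Reactants: 10 triol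
Product: 11 tetrakis(triethylsilyl) ether of (2R,3S,4S,5R,6R)-2,4,6-trimethyloct-7-ene-1,3,4,5-tetrol
Conditions: TESOTf (5 equiv), 2,6-lutidine, CH2Cl2, 0 °C → rt
Reagents that add atoms: triethylsilyl triflate, CC[Si](CC)(CC)OS(=O)(=O)C(F)(F)F
Why: Exhaustive silylation with the silyl triflate is reactive enough for the hindered tertiary C4 hydroxyl and blocks every hydroxyl group that could later lactonise onto C1.

Step 8
Reactants: 11 tetrasilyl ether alkene
Product: 13 (2S,3R,4R,5S,6R)-2,4,6-trimethyl-3,4,5,7-tetrakis(triethylsilyloxy)heptanal, via ozonide 12 (not isolated)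
Conditions: O3, CH2Cl2, −78 °C; PPh3, −78 °C → rt
Reagents that add atoms: ozone, [O-][O+]=O
Why: Ozonolysis of the only C=C bond and reductive cleavage of the ozonide 12 give the C1 aldehyde under non-basic conditions that should not epimerise C2.

Step 9
Reactants: 13 C1 aldehyde
Product: 14 (2S,3R,4R,5S,6R)-2,4,6-trimethyl-3,4,5,7-tetrakis(triethylsilyloxy)heptanoic acid
Conditions: NaClO2, NaH2PO4, 2-methylbut-2-ene, t-BuOH/H2O, 0 °C → rt
Reagents that add atoms: sodium chlorite, [Na+].[O-]Cl=O
Why: Pinnick oxidation converts the aldehyde into the acid under buffered, non-epimerising conditions with the alkene as hypochlorite scavenger.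

Step 10
Reactants: 14 C1 acid
Product: 15 ethenyl (2S,3R,4R,5S,6R)-2,4,6-trimethyl-3,4,5,7-tetrakis(triethylsilyloxy)heptanoate
Conditions: vinyl acetate (solvent), Pd(OAc)2 (5 mol %), KOH (10 mol %), rt → 40 °C
Reagents that add atoms: vinyl acetate, CC(=O)OC=C
Why: Palladium-catalysed transvinylation (oxypalladation of vinyl acetate by the carboxylate, then β-acetate elimination) gives the vinyl ester under neutral conditions that leave the silyl ethers and C2 untouched.

Step 11
Reactants: 15 vinyl ester
Product: 16 ethenyl (2S,3R,4R,5S,6S)-2,4,6-trimethyl-7-oxo-3,4,5-tris(triethylsilyloxy)heptanoate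
Conditions: (COCl)2, DMSO, CH2Cl2, −78 → −30 °C; i-Pr2NEt, −78 → 0 °C
Reagents that add atoms: none
Why: Selective Swern oxidative desilylation of the primary silyl ether gives the C7 aldehyde in the presence of the secondary and tertiary silyl ethers and of the vinyl ester, and the hindered base at low temperature limits epimerisation at C6.

Step 12
Reactants: 16 vinyl ester aldehyde
Product: 18 (3S,4R,5R,6S,7R,8R,9S)-8-hydroxy-3,5,7,9-tetramethyl-4,5,6-tris(triethylsilyloxy)oxonan-2-one, via alkylchromium dichloride 17 (not isolated)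
Conditions: Co(salen)Cl (20 mol %; salen = N,N′-bis(3,5-di-tert-butylsalicylidene)ethane-1,2-diamine dianion), CrCl3(THF)3 (40 mol %), Ph(i-PrO)SiH2 (2.5 equiv), THF, slow addition of 16 (final 0.002 M), rt; aq. NH4Cl work-up
Reagents that add atoms: none
Why: Proposed new method: a trivalent cobalt hydride formed from Co(salen)Cl and the silane transfers a hydrogen atom to the terminal carbon of the vinyl ester (Markovnikov MHAT), which creates the C8 methyl group and a secondary α-acyloxy radical at C8 that is captured by divalent chromium to give the α-acyloxyalkyl trivalent chromium species 17, the electron that returns trivalent to divalent chromium coming from the cobalt/silane cycle so that the silane is the only stoichiometric reagent. 17 adds to the C7 aldehyde through a closed four-centre Nozaki–Hiyama-type transition state, which forms C7–C8 and closes the nine-membered lactone ring (O1, C1–C8) in a 9-exo-trig mode, the carbonyl oxygen staying outside the ring as the C7 alkoxide. The closest known reaction type is the cobalt/chromium dual-catalysed branch-selective reductive coupling of unactivated alkenes with aldehydes, supported by Nozaki–Hiyama–Kishi medium-ring closures and by the stability and aldehyde additions of α-acyloxyalkyl zinc–copper reagents; new are the enol ester as hydrogen-atom acceptor and the intramolecular medium-ring setting. C7 is controlled by the C6 stereocentre (Felkin–Anh attack, C6-methyl and C7-OH syn) and C8 by the cyclic transition state, in which the C8 methyl is expected to point to the outside of the forming ring and so trans to the C7 oxygen (7,8-anti); as the carbon–chromium bond forms from a planar radical, both faces of C8 can feed the lower transition state. The step needs hydrogen-atom transfer to a single C=C bond (16 has no other alkene, the unsaturated side chain being attached afterwards), capture of the radical by chromium faster than its reduction and ring closure faster than intermolecular addition, which the five-membered chelation of chromium by the ester carbonyl (also disfavouring 1,2-acyl shift), the fully silylated chain (no hydroxyl that could lactonise onto the activated ester) and high dilution are meant to secure.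

Step 13
Reactants: 19 rac-hept-1-yn-3-ol
Product: 20 hept-1-yn-3-one
Conditions: Dess–Martin periodinane, NaHCO3, CH2Cl2, 0 °C → rt
Reagents that add atoms: none
Why: Dess–Martin oxidation of the propargylic alcohol gives the ynone without attack on the terminal alkyne.

Step 14
Reactants: 20 ynone
Product: 21 (R)-hept-1-yn-3-ol
Conditions: (R)-Alpine-Borane (B-isopinocampheyl-9-BBN from (+)-α-pinene), neat, rt; CH3CHO; ethanolamine, Et2O
Reagents that add atoms: none
Why: Midland Alpine-Borane reduction, in which hydride is delivered from the pinanyl group through a boat-like six-membered transition state with the small alkynyl group next to the pinane methyl, should give the (R)-propargylic alcohol with the reagent from (+)-α-pinene.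

Step 15
Reactants: 21 (R)-propargylic alcohol
Product: 22 (R)-tert-butyl(hept-1-yn-3-yloxy)dimethylsilane
Conditions: TBSCl, imidazole, DMF, rt
Reagents that add atoms: tert-butyldimethylsilyl chloride, CC(C)(C)[Si](C)(C)Cl
Why: Standard silylation of the secondary alcohol, with no change at the stereocentre.

Step 16
Reactants: 22 silyl ether alkyne
Product: 24 (R)-4-(tert-butyldimethylsilyloxy)oct-2-ynoic acid, via lithium acetylide 23 (not isolated)
Conditions: n-BuLi, THF, −78 °C; CO2 (g), −78 °C → 0 °C; cold 1 M HCl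
Reagents that add atoms: carbon dioxide, O=C=O
Why: Deprotonation of the terminal alkyne and carboxylation of the acetylide 23 with CO2 give the alkynoic acid.

Step 17
Reactants: 18 hydroxy lactone; 24 alkynoic acid
Product: 25 (3S,4R,5R,6S,7R,8R,9S)-3,5,7,9-tetramethyl-2-oxo-4,5,6-tris(triethylsilyloxy)oxonan-8-yl (R)-4-(tert-butyldimethylsilyloxy)oct-2-ynoate
Conditions: DIC, DMAP (10 mol %), CH2Cl2, −20 → 0 °C
Reagents that add atoms: none
Why: Steglich esterification acylates the only free hydroxyl, the C7–OH set free by the ring closure, and low temperature with catalytic DMAP limits conjugate addition to the alkynoate.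

Step 18
Reactants: 25 silylated alkynoate
Product: 26 (3S,4R,5R,6S,7S,8R,9S)-4,5,6-trihydroxy-3,5,7,9-tetramethyl-2-oxooxonan-8-yl (R)-4-hydroxyoct-2-ynoate
Conditions: HF·pyridine, pyridine, THF, 0 °C → rt
Reagents that add atoms: none
Why: Buffered fluoride desilylation removes the three triethylsilyl ethers and the TBS ether under mildly acidic, non-nucleophilic conditions chosen to limit translactonisation by the freed C4 and C5 hydroxyls, while the side chain, still an alkynoate, cannot close to a butenolide.

Step 19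
Reactants: 26 tetrahydroxy alkynoate
Product: 27 (3S,4R,5R,6S,7S,8R,9S)-4,5,6-trihydroxy-3,5,7,9-tetramethyl-2-oxooxonan-8-yl (2Z,4R)-4-hydroxyoct-2-enoate (CNP0205075.3)
Conditions: H2 (1 atm), Pd/CaCO3 poisoned with Pb(OAc)2 (Lindlar catalyst), quinoline, EtOAc, rt
Reagents that add atoms: none
Why: Lindlar semi-hydrogenation adds H2 syn to the alkyne and gives the (Z)-enoate under neutral conditions as the last step, so the (Z)-γ-hydroxy enoate never meets acid or base.

**Compound list**

1 | (S)-4-benzyl-3-propanoyl-1,3-oxazolidin-2-one | CCC(=O)N1[C@@H](Cc2ccccc2)COC1=O | starting material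
2 | methacrolein | CC(=C)C=O | starting material
3 | (Z)-dibutylboron enolate of 1 | C/C=C(\OB(CCCC)CCCC)N1[C@@H](Cc2ccccc2)COC1=O | intermediate
4 | (S)-4-benzyl-3-[(2S,3S)-3-hydroxy-2,4-dimethylpent-4-enoyl]-1,3-oxazolidin-2-one | O=C(N1[C@@H](Cc2ccccc2)COC1=O)[C@@H](C)[C@H](O)C(C)=C | intermediate
5 | (S)-4-benzyl-3-{(2S,3S)-3-hydroxy-2-methyl-3-[(2R)-2-methyloxiran-2-yl]propanoyl}-1,3-oxazolidin-2-one | O=C(N1[C@@H](Cc2ccccc2)COC1=O)[C@@H](C)[C@H](O)[C@@]2(C)CO2 | intermediate
6 | (3S,4S,5S)-4-hydroxy-5-(hydroxymethyl)-3,5-dimethyloxolan-2-one | O=C1[C@@H](C)[C@H](O)[C@](C)(CO)O1 | intermediate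
7 | (3S,4S,5S)-3,5-dimethyl-4-(triethylsilyloxy)-5-[(triethylsilyloxy)methyl]oxolan-2-one | O=C1[C@@H](C)[C@H](O[Si](CC)(CC)CC)[C@](C)(CO[Si](CC)(CC)CC)O1 | intermediate
8 | (2R,3S,4S)-2,4-dimethyl-5-oxo-3-(triethylsilyloxy)oxolane-2-carbaldehyde | O=C1[C@@H](C)[C@H](O[Si](CC)(CC)CC)[C@](C)(C=O)O1 | intermediate
9 | (3S,4S,5S)-5-[(1R,2R)-1-hydroxy-2-methylbut-3-en-1-yl]-3,5-dimethyl-4-(triethylsilyloxy)oxolan-2-one | O=C1[C@@H](C)[C@H](O[Si](CC)(CC)CC)[C@](C)([C@H](O)[C@H](C)C=C)O1 | intermediate
10 | (2R,3S,4S,5R,6R)-2,4,6-trimethyl-3-(triethylsilyloxy)oct-7-ene-1,4,5-triol | OC[C@@H](C)[C@H](O[Si](CC)(CC)CC)[C@@](C)(O)[C@H](O)[C@H](C)C=C | intermediate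
11 | tetrakis(triethylsilyl) ether of (2R,3S,4S,5R,6R)-2,4,6-trimethyloct-7-ene-1,3,4,5-tetrol | CC[Si](CC)(CC)OC[C@@H](C)[C@H](O[Si](CC)(CC)CC)[C@@](C)(O[Si](CC)(CC)CC)[C@H](O[Si](CC)(CC)CC)[C@H](C)C=C | intermediate
12 | ozonide (1,2,4-trioxolane) of 11 | CC[Si](CC)(CC)OC[C@@H](C)[C@H](O[Si](CC)(CC)CC)[C@@](C)(O[Si](CC)(CC)CC)[C@H](O[Si](CC)(CC)CC)[C@H](C)C1OCOO1 | intermediate
13 | (2S,3R,4R,5S,6R)-2,4,6-trimethyl-3,4,5,7-tetrakis(triethylsilyloxy)heptanal | CC[Si](CC)(CC)OC[C@@H](C)[C@H](O[Si](CC)(CC)CC)[C@@](C)(O[Si](CC)(CC)CC)[C@H](O[Si](CC)(CC)CC)[C@H](C)C=O | intermediate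
14 | (2S,3R,4R,5S,6R)-2,4,6-trimethyl-3,4,5,7-tetrakis(triethylsilyloxy)heptanoic acid | CC[Si](CC)(CC)OC[C@@H](C)[C@H](O[Si](CC)(CC)CC)[C@@](C)(O[Si](CC)(CC)CC)[C@H](O[Si](CC)(CC)CC)[C@H](C)C(=O)O | intermediate
15 | ethenyl (2S,3R,4R,5S,6R)-2,4,6-trimethyl-3,4,5,7-tetrakis(triethylsilyloxy)heptanoate | CC[Si](CC)(CC)OC[C@@H](C)[C@H](O[Si](CC)(CC)CC)[C@@](C)(O[Si](CC)(CC)CC)[C@H](O[Si](CC)(CC)CC)[C@H](C)C(=O)OC=C | intermediate
16 | ethenyl (2S,3R,4R,5S,6S)-2,4,6-trimethyl-7-oxo-3,4,5-tris(triethylsilyloxy)heptanoate | O=C[C@@H](C)[C@H](O[Si](CC)(CC)CC)[C@@](C)(O[Si](CC)(CC)CC)[C@H](O[Si](CC)(CC)CC)[C@H](C)C(=O)OC=C | intermediate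
17 | 1-(dichlorochromio)ethyl ester corresponding to 16 (C8 alkylchromium, C8 configuration labile) | O=C[C@@H](C)[C@H](O[Si](CC)(CC)CC)[C@@](C)(O[Si](CC)(CC)CC)[C@H](O[Si](CC)(CC)CC)[C@H](C)C(=O)OC(C)[Cr](Cl)Cl | intermediate
18 | (3S,4R,5R,6S,7R,8R,9S)-8-hydroxy-3,5,7,9-tetramethyl-4,5,6-tris(triethylsilyloxy)oxonan-2-one | O[C@@H]1[C@@H](C)[C@H](O[Si](CC)(CC)CC)[C@@](C)(O[Si](CC)(CC)CC)[C@H](O[Si](CC)(CC)CC)[C@H](C)C(=O)O[C@H]1C | intermediate
19 | rac-hept-1-yn-3-ol | CCCCC(O)C#C | starting material
20 | hept-1-yn-3-one | CCCCC(=O)C#C | intermediate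
21 | (R)-hept-1-yn-3-ol | CCCC[C@@H](O)C#C | intermediate
22 | (R)-tert-butyl(hept-1-yn-3-yloxy)dimethylsilane | CCCC[C@@H](O[Si](C)(C)C(C)(C)C)C#C | intermediate
23 | lithium acetylide of 22 | CCCC[C@@H](O[Si](C)(C)C(C)(C)C)C#C[Li] | intermediate
24 | (R)-4-(tert-butyldimethylsilyloxy)oct-2-ynoic acid | CCCC[C@@H](O[Si](C)(C)C(C)(C)C)C#CC(=O)O | intermediate
25 | (3S,4R,5R,6S,7R,8R,9S)-3,5,7,9-tetramethyl-2-oxo-4,5,6-tris(triethylsilyloxy)oxonan-8-yl (R)-4-(tert-butyldimethylsilyloxy)oct-2-ynoate | CCCC[C@@H](O[Si](C)(C)C(C)(C)C)C#CC(=O)O[C@@H]1[C@@H](C)[C@H](O[Si](CC)(CC)CC)[C@@](C)(O[Si](CC)(CC)CC)[C@H](O[Si](CC)(CC)CC)[C@H](C)C(=O)O[C@H]1C | intermediate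
26 | (3S,4R,5R,6S,7S,8R,9S)-4,5,6-trihydroxy-3,5,7,9-tetramethyl-2-oxooxonan-8-yl (R)-4-hydroxyoct-2-ynoate | CCCC[C@@H](O)C#CC(=O)O[C@@H]1[C@@H](C)[C@H](O)[C@@](C)(O)[C@H](O)[C@H](C)C(=O)O[C@H]1C | intermediate
27 | (3S,4R,5R,6S,7S,8R,9S)-4,5,6-trihydroxy-3,5,7,9-tetramethyl-2-oxooxonan-8-yl (2Z,4R)-4-hydroxyoct-2-enoate | CCCC[C@@H](O)/C=C\C(=O)O[C@@H]1[C@@H](C)[C@H](O)[C@@](C)(O)[C@H](O)[C@H](C)C(=O)O[C@H]1C | target

**Step count**

Total: 19 steps. Longest linear sequence: 15 steps (steps 1–12 and 17–19); the side-chain acid takes 4 steps (13–16).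

**Steps most likely to fail**

1. Step 12 (the step that carries the label). What may go wrong: net hydrogenation of the vinyl ester or hydrosilylation of the aldehyde before the radical is captured by chromium, intermolecular addition instead of nine-ring closure, poor facial selectivity at C7 or C8, and 1,2-shift of the lactone acyl group to the new C7 alkoxide (ring contraction). The fallback uses known chemistry only, closes the ring at the O1–C1 bond and makes C7–C8 intermolecularly; it sets out from 11. Swern oxidation of the primary silyl ether gives the C7 aldehyde F1. Felkin–Anh addition of 1-ethoxyvinyllithium, with alkylation of the resulting alkoxide in the same flask by 4-methoxybenzyl bromide, gives the enol ether F2, which dilute acid hydrolyses to the α-(4-methoxybenzyloxy) methyl ketone F3. Chelation-controlled reduction with Zn(BH4)2 gives the 7,8-anti alcohol F4. Ozonolysis of the terminal alkene gives the C1 aldehyde F5 and Pinnick oxidation the seco acid F6. Shiina macrolactonisation (MNBA, DMAP, Et3N, high dilution) gives the nine-membered lactone PMB ether F7; DDQ removes the PMB group and the route is rejoined at 18.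

2. Step 5. What may go wrong: the reagent-controlled addition runs against the Felkin/Cornforth preference of the α-oxygenated quaternary aldehyde, so facial selectivity at C3 may erode, and the hindered aldehyde may react so slowly that the crotylborane isomerises. The fallback works under substrate control and sets out from 8. Achiral (Z)-crotylboronic acid pinacol ester adds with the intrinsic Felkin/Cornforth sense and 2,3-syn topology to give the C3-epimeric homoallylic alcohol F8, which already has the required C2 configuration. Dess–Martin oxidation gives the β,γ-unsaturated ketone F9. Reduction with LiBH(s-Bu)3 at −78 °C, in which the Felkin–Anh preferences of C2 and C4 point the same way, should give the (3R)-carbinol, and the route is rejoined at 9.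

3. Step 2. What may go wrong: the weakly nucleophilic imide carbonyl may open the epoxide too slowly, so that semipinacol rearrangement of the epoxy alcohol, opening at the primary carbon or incomplete release of the auxiliary compete. The fallback uses a free carboxylic acid as the internal nucleophile and sets out from 4. LiOH/H2O2 removes the auxiliary to give the β-hydroxy acid F10. The same vanadium-directed epoxidation gives the epoxy acid F11, which lactonises spontaneously by 5-exo attack of the acid on the tertiary epoxide carbon with inversion, and the route is rejoined at 6.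

Further compounds
F1 | step 12 | (2S,3S,4S,5R,6R)-2,4,6-trimethyl-3,4,5-tris(triethylsilyloxy)oct-7-enal | O=C[C@@H](C)[C@H](O[Si](CC)(CC)CC)[C@@](C)(O[Si](CC)(CC)CC)[C@H](O[Si](CC)(CC)CC)[C@H](C)C=C
F2 | step 12 | C7 4-methoxybenzyl ether of the 1-ethoxyvinyl adduct of F1 (enol ether) | COc1ccc(CO[C@@H](C(=C)OCC)[C@@H](C)[C@H](O[Si](CC)(CC)CC)[C@@](C)(O[Si](CC)(CC)CC)[C@H](O[Si](CC)(CC)CC)[C@H](C)C=C)cc1
F3 | step 12 | C8 methyl ketone with C7 4-methoxybenzyl ether | COc1ccc(CO[C@@H](C(C)=O)[C@@H](C)[C@H](O[Si](CC)(CC)CC)[C@@](C)(O[Si](CC)(CC)CC)[C@H](O[Si](CC)(CC)CC)[C@H](C)C=C)cc1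
F4 | step 12 | (8S)-alcohol with C7 4-methoxybenzyl ether (7,8-anti) | COc1ccc(CO[C@@H]([C@H](C)O)[C@@H](C)[C@H](O[Si](CC)(CC)CC)[C@@](C)(O[Si](CC)(CC)CC)[C@H](O[Si](CC)(CC)CC)[C@H](C)C=C)cc1
F5 | step 12 | C1 aldehyde of F4 | COc1ccc(CO[C@@H]([C@H](C)O)[C@@H](C)[C@H](O[Si](CC)(CC)CC)[C@@](C)(O[Si](CC)(CC)CC)[C@H](O[Si](CC)(CC)CC)[C@H](C)C=O)cc1
F6 | step 12 | seco acid (C1 acid, C8 alcohol, C7 4-methoxybenzyl ether) | COc1ccc(CO[C@@H]([C@H](C)O)[C@@H](C)[C@H](O[Si](CC)(CC)CC)[C@@](C)(O[Si](CC)(CC)CC)[C@H](O[Si](CC)(CC)CC)[C@H](C)C(=O)O)cc1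
F7 | step 12 | C7 4-methoxybenzyl ether of 18 | COc1ccc(CO[C@@H]2[C@@H](C)[C@H](O[Si](CC)(CC)CC)[C@@](C)(O[Si](CC)(CC)CC)[C@H](O[Si](CC)(CC)CC)[C@H](C)C(=O)O[C@H]2C)cc1
F8 | step 5 | (3S,4S,5S)-5-[(1S,2R)-1-hydroxy-2-methylbut-3-en-1-yl]-3,5-dimethyl-4-(triethylsilyloxy)oxolan-2-one | O=C1[C@@H](C)[C@H](O[Si](CC)(CC)CC)[C@](C)([C@@H](O)[C@H](C)C=C)O1
F9 | step 5 | (3S,4S,5R)-3,5-dimethyl-5-[(2R)-2-methylbut-3-enoyl]-4-(triethylsilyloxy)oxolan-2-one | O=C1[C@@H](C)[C@H](O[Si](CC)(CC)CC)[C@](C)(C(=O)[C@H](C)C=C)O1
F10 | step 2 | (2S,3S)-3-hydroxy-2,4-dimethylpent-4-enoic acid | OC(=O)[C@@H](C)[C@H](O)C(C)=C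
F11 | step 2 | (2S,3S)-3-hydroxy-2-methyl-3-[(2R)-2-methyloxiran-2-yl]propanoic acid | OC(=O)[C@@H](C)[C@H](O)[C@@]1(C)CO1
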